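**Retrosynthetic overview**

- The target is the bis-N-Boc compound 17 with both carbamates removed; 17 is cut at two bonds of its cyclohexene ring, C1–Cα (quaternary carbon to styryl) and C6–C5′ (benzylic CH to indole).
- Feature that carries the strategy: the ring C1(Me)(styryl)–C2H2–C3H2–C4(Me)=C5H–C6H(indol-5-yl) has the C1 styryl and C6 indolyl groups cis, with C4(Me)=C5 next to C6. This is the pattern of a syn 1,2-addition of an alkenyl group (at C1) and an aryl group (at C6) across one double bond of the symmetric 1,4-dimethylcyclohexa-1,3-diene.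
- Three components: diene 3 (from p-xylene), (E)-vinyl iodide 16 and boronic acid 11. Both indole partners come from one bromoindole 8.
- Ring order: the two indole pyrrole rings are closed first, by one Fischer indolisation that serves both halves. The carbocycle is never closed; it is the ring of p-xylene carried through reduction and isomerisation.

Key step: step 11

Remark: which antipode of the PyrOx ligand leads to the (1R,6R) series cannot be predicted for this new substrate class; the one that gives this series is meant, and the first run will show which it is.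

**Route**

Step 1
Reactants: 1 p-xylene
Product: 2 1,4-dimethylcyclohexa-1,4-diene
Conditions: Li, NH3(l)/THF, EtOH, −78 to −33 °C; NH4Cl quench
Reagents that add atoms: none
Why: Birch reduction: electron transfer and protonation at two para-related unsubstituted ring carbons leave both methyl groups on the remaining alkenes of the skipped diene.

Step 2
Reactants: 2 1,4-dimethylcyclohexa-1,4-diene
Product: 3 1,4-dimethylcyclohexa-1,3-diene
Conditions: KOtBu (0.3 equiv), DMSO, 60 °C; distillation, then AgNO3–SiO2 (pentane)
Reagents that add atoms: none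
Why: Base-mediated prototropic isomerisation through the pentadienyl anion equilibrates the skipped diene with its conjugated isomers, of which the 1,3-diene with two trisubstituted alkenes is expected to be favoured; residual skipped diene and p-xylene are removed on silver nitrate-impregnated silica.

Step 3
Reactants: 4 methyl 3,3-dimethylpent-4-enoate
Product: 5 3,3-dimethylpent-4-enal
Conditions: DIBAL-H (1.05 equiv), CH2Cl2, −78 °C; MeOH, then aq. Rochelle salt
Reagents that add atoms: none
Why: DIBAL-H partial reduction of an ester: the tetrahedral aluminium hemiacetal is stable at −78 °C and releases the aldehyde only on work-up, and the isolated alkene is inert.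

Step 4
Reactants: 5 3,3-dimethylpent-4-enal; 6 (4-bromophenyl)hydrazine (charged as its hydrochloride)
Product: 8 5-bromo-3-(2-methylbut-3-en-2-yl)-1H-indole, via hydrazone 7 (not isolated)
Conditions: EtOH, rt; then AcOH, 90 °C
Reagents that add atoms: none
Why: Fischer indole synthesis: the ene-hydrazine tautomer of 7 undergoes [3,3]-sigmatropic rearrangement, cyclisation and loss of ammonia, so the α-carbon carrying the 1,1-dimethylallyl group becomes C3 and the para bromine can only end at C5.

Step 5
Reactants: 8 5-bromo-3-(2-methylbut-3-en-2-yl)-1H-indole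
Product: 9 tert-butyl 5-bromo-3-(2-methylbut-3-en-2-yl)indole-1-carboxylate
Conditions: Boc2O (1.2 equiv), DMAP (0.1 equiv), MeCN, rt
Reagents that add atoms: di-tert-butyl dicarbonate, CC(C)(C)OC(=O)OC(=O)OC(C)(C)C
Why: DMAP-catalysed N-acylation of the indole nitrogen with Boc anhydride.

Step 6
Reactants: 9 tert-butyl 5-bromo-3-(2-methylbut-3-en-2-yl)indole-1-carboxylate
Product: 10 tert-butyl 3-(2-methylbut-3-en-2-yl)-5-(4,4,5,5-tetramethyl-1,3,2-dioxaborolan-2-yl)indole-1-carboxylate
Conditions: B2pin2 (1.2 equiv), Pd(dppf)Cl2·CH2Cl2 (3 mol%), KOAc (3 equiv), 1,4-dioxane, 85 °C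
Reagents that add atoms: bis(pinacolato)diboron, CC1(C)OB(OC1(C)C)B1OC(C)(C)C(C)(C)O1
Why: Miyaura borylation: oxidative addition of the aryl bromide, acetate-assisted transmetallation from the diboron and reductive elimination, under weakly basic anhydrous conditions that leave the carbamate and the hindered vinyl group alone.

Step 7
Reactants: 10 tert-butyl 3-(2-methylbut-3-en-2-yl)-5-(4,4,5,5-tetramethyl-1,3,2-dioxaborolan-2-yl)indole-1-carboxylate
Product: 11 [1-(tert-butoxycarbonyl)-3-(2-methylbut-3-en-2-yl)indol-5-yl]boronic acid
Conditions: NaIO4 (3 equiv), NH4OAc (3 equiv), acetone/H2O, rt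
Reagents that add atoms: water, O
Why: Hydrolysis of the pinacol boronate is driven by periodate cleavage of the released pinacol; the N-Boc indole and the monosubstituted alkene do not react with periodate at room temperature.

Step 8
Reactants: 8 5-bromo-3-(2-methylbut-3-en-2-yl)-1H-indole
Product: 14 3-(2-methylbut-3-en-2-yl)-1H-indole-5-carbaldehyde, via potassium indolide 12 (not isolated), via lithiated indolide 13 (not isolated)
Conditions: KH (1.1 equiv), THF, 0 °C; t-BuLi (2.1 equiv), −78 °C; DMF (3 equiv), −78 °C to rt; sat. aq. NH4Cl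
Reagents that add atoms: N,N-dimethylformamide, CN(C)C=O
Why: Deprotonation of N–H with KH masks the acidic site, bromine–lithium exchange with two equivalents of t-BuLi gives the C5 aryllithium, and DMF formylates it (Bouveault-type formylation).

Step 9
Reactants: 14 3-(2-methylbut-3-en-2-yl)-1H-indole-5-carbaldehyde
Product: 15 tert-butyl 5-formyl-3-(2-methylbut-3-en-2-yl)indole-1-carboxylate
Conditions: Boc2O (1.2 equiv), DMAP (0.1 equiv), MeCN, rt
Reagents that add atoms: di-tert-butyl dicarbonate, CC(C)(C)OC(=O)OC(=O)OC(C)(C)C
Why: DMAP-catalysed N-acylation of the indole nitrogen, to which the aryl aldehyde is inert.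

Step 10
Reactants: 15 tert-butyl 5-formyl-3-(2-methylbut-3-en-2-yl)indole-1-carboxylate
Product: 16 tert-butyl 5-[(E)-2-iodoethenyl]-3-(2-methylbut-3-en-2-yl)indole-1-carboxylate
Conditions: CrCl2 (6 equiv), CHI3 (2 equiv), THF/1,4-dioxane, 0 °C to rt, dark
Reagents that add atoms: iodoform, IC(I)I
Why: Takai olefination: the geminal dichromium species from iodoform adds to the aldehyde and anti elimination gives the (E)-vinyl iodide, the selectivity being high for aryl aldehydes.

Step 11
Reactants: 3 1,4-dimethylcyclohexa-1,3-diene; 16 tert-butyl 5-[(E)-2-iodoethenyl]-3-(2-methylbut-3-en-2-yl)indole-1-carboxylate; 11 [1-(tert-butoxycarbonyl)-3-(2-methylbut-3-en-2-yl)indol-5-yl]boronic acid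
Product: 17 tert-butyl 5-[(1R,6R)-6-[(E)-2-[1-(tert-butoxycarbonyl)-3-(2-methylbut-3-en-2-yl)indol-5-yl]ethenyl]-3,6-dimethylcyclohex-2-en-1-yl]-3-(2-methylbut-3-en-2-yl)indole-1-carboxylate (styryl cis to indolyl)
Conditions: Pd2(dba)3·CHCl3 (5 mol%), 4-tert-butyl-2-[5-(trifluoromethyl)pyridin-2-yl]-4,5-dihydrooxazole (12 mol%, the enantiomer that delivers (1R,6R)-17), Ag2CO3 (1.2 equiv), 3 (5 equiv), DMA, 30 °C; 11 (1.5 equiv) added over 6 h
Reagents that add atoms: none
Why: Proposed new method: oxidative addition of 16 to the ligated Pd(0) and iodide abstraction by silver should give a cationic (E)-alkenylpalladium(II) that coordinates the cisoid diene 3 and inserts syn, forming the C–C bond at a methyl-bearing terminus because only this places palladium in an η3-allyl over the next three ring carbons; carbonate-assisted transmetallation from 11 and inner-sphere reductive elimination at the secondary allyl terminus then give 17 and return Pd(0). The closest known reaction types are the palladium-catalysed three-component 1,2-alkenylarylation and 1,2-diarylation of terminal 1,3-dienes with alkenyl triflates or arenediazonium salts and arylboronic acids, and the enantioselective intermolecular Heck insertions of cationic alkenyl- and arylpalladium PyrOx complexes into trisubstituted alkenes that create quaternary carbons; insertion at a trisubstituted terminus of a cyclic diene combined with arylation of the resulting allyl is not known. No ring is closed, the carbocycle being that of the diene. The quaternary centre is set in the insertion, in which the chiral N,N-ligand must choose between the two enantiotopic faces of the achiral diene (its two termini are homotopic, so no regiochemical question arises), and the benzylic centre is set relative to it because palladium remains on the face it added to and hands the aryl group to that face, cis to the styryl group. The step needs insertion to outrun direct Suzuki coupling of 16 with 11 and Heck insertion into the two neopentyl-type vinyl groups, for which the conjugated diene is used in large excess and 11 is fed slowly, and it needs 1,2- rather than 1,4-arylation, which the preference of reductive elimination for the secondary over the methyl-substituted tertiary allyl terminus should secure. β-Hydride elimination is disfavoured since the carbon next to the first palladium-bound carbon is quaternary and the only other pathway runs through the tertiary σ-allyl isomer.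

Step 12
Reactants: 17 tert-butyl 5-[(1R,6R)-6-[(E)-2-[1-(tert-butoxycarbonyl)-3-(2-methylbut-3-en-2-yl)indol-5-yl]ethenyl]-3,6-dimethylcyclohex-2-en-1-yl]-3-(2-methylbut-3-en-2-yl)indole-1-carboxylate
Product: 18 5-[(1R,6R)-3,6-dimethyl-6-[(E)-2-[3-(2-methylbut-3-en-2-yl)-1H-indol-5-yl]ethenyl]cyclohex-2-en-1-yl]-3-(2-methylbut-3-en-2-yl)-1H-indole (EANPDB:ANNO_00014)
Conditions: K2CO3 (3 equiv), MeOH/THF, 50 °C
Reagents that add atoms: none
Why: Base-catalysed methanolysis of the two N-acylindole-type carbamates (indolide is a good leaving group) removes both Boc groups without acid, so the acid-labile 1,1-dimethylallyl groups, the trisubstituted alkene and both stereocentres are untouched.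

**Compound list**

1 | p-xylene | Cc1ccc(C)cc1 | starting material
2 | 1,4-dimethylcyclohexa-1,4-diene | CC1=CCC(C)=CC1 | intermediate
3 | 1,4-dimethylcyclohexa-1,3-diene | CC1=CC=C(C)CC1 | intermediate
4 | methyl 3,3-dimethylpent-4-enoate | COC(=O)CC(C)(C)C=C | starting material
5 | 3,3-dimethylpent-4-enal | O=CCC(C)(C)C=C | intermediate
6 | (4-bromophenyl)hydrazine | NNc1ccc(Br)cc1 | starting material
7 | (E)-1-(4-bromophenyl)-2-(3,3-dimethylpent-4-en-1-ylidene)hydrazine | C=CC(C)(C)C/C=N/Nc1ccc(Br)cc1 | intermediate (not isolated)
8 | 5-bromo-3-(2-methylbut-3-en-2-yl)-1H-indole | C=CC(C)(C)c1c[nH]c2ccc(Br)cc12 | intermediate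
9 | tert-butyl 5-bromo-3-(2-methylbut-3-en-2-yl)indole-1-carboxylate | C=CC(C)(C)c1cn(C(=O)OC(C)(C)C)c2ccc(Br)cc12 | intermediate
10 | tert-butyl 3-(2-methylbut-3-en-2-yl)-5-(4,4,5,5-tetramethyl-1,3,2-dioxaborolan-2-yl)indole-1-carboxylate | C=CC(C)(C)c1cn(C(=O)OC(C)(C)C)c2ccc(B3OC(C)(C)C(C)(C)O3)cc12 | intermediate
11 | [1-(tert-butoxycarbonyl)-3-(2-methylbut-3-en-2-yl)indol-5-yl]boronic acid | C=CC(C)(C)c1cn(C(=O)OC(C)(C)C)c2ccc(B(O)O)cc12 | intermediate
12 | potassium 5-bromo-3-(2-methylbut-3-en-2-yl)indol-1-ide | C=CC(C)(C)c1c[n-]c2ccc(Br)cc12.[K+] | intermediate (not isolated)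
13 | potassium 5-lithio-3-(2-methylbut-3-en-2-yl)indol-1-ide | C=CC(C)(C)c1c[n-]c2ccc([Li])cc12.[K+] | intermediate (not isolated)
14 | 3-(2-methylbut-3-en-2-yl)-1H-indole-5-carbaldehyde | C=CC(C)(C)c1c[nH]c2ccc(C=O)cc12 | intermediate
15 | tert-butyl 5-formyl-3-(2-methylbut-3-en-2-yl)indole-1-carboxylate | C=CC(C)(C)c1cn(C(=O)OC(C)(C)C)c2ccc(C=O)cc12 | intermediate
16 | tert-butyl 5-[(E)-2-iodoethenyl]-3-(2-methylbut-3-en-2-yl)indole-1-carboxylate | C=CC(C)(C)c1cn(C(=O)OC(C)(C)C)c2ccc(/C=C/I)cc12 | intermediate
17 | tert-butyl 5-[(1R,6R)-6-[(E)-2-[1-(tert-butoxycarbonyl)-3-(2-methylbut-3-en-2-yl)indol-5-yl]ethenyl]-3,6-dimethylcyclohex-2-en-1-yl]-3-(2-methylbut-3-en-2-yl)indole-1-carboxylate | C=CC(C)(C)c1cn(C(=O)OC(C)(C)C)c2ccc(/C=C/[C@@]3(C)CCC(C)=C[C@H]3c3ccc4n(C(=O)OC(C)(C)C)cc(C(C)(C)C=C)c4c3)cc12 | intermediate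
18 | 5-[(1R,6R)-3,6-dimethyl-6-[(E)-2-[3-(2-methylbut-3-en-2-yl)-1H-indol-5-yl]ethenyl]cyclohex-2-en-1-yl]-3-(2-methylbut-3-en-2-yl)-1H-indole | C=CC(C)(C)c1c[nH]c2ccc(/C=C/[C@@]3(C)CCC(C)=C[C@H]3c3ccc4[nH]cc(C(C)(C)C=C)c4c3)cc12 | target

**Step count and risks**

Total step count: 12. Longest linear sequence: 7 steps (from 4 through steps 3, 4, 5, 6, 7, 11, 12, or equally through steps 3, 4, 8, 9, 10, 11, 12).

Steps most likely to fail:

1. Step 11 (proposed new method).
   - What may go wrong: insertion into the trisubstituted diene terminus may be too slow, so that direct Suzuki coupling of 16 with 11, or Heck insertion into the terminal vinyl groups, consumes the alkenylpalladium. Facial selectivity of the insertion may be poor. Arylation may go to the methyl-bearing allyl terminus, or the allyl may collapse by β-hydride elimination.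
   - Fallback with known chemistry, setting out from 16 and returning at 17: Suzuki–Miyaura coupling of 16 with isopropenylboronic acid pinacol ester (Pd(dppf)Cl2, K3PO4, THF/H2O, 50 °C) would give the diene tert-butyl 5-[(1E)-3-methylbuta-1,3-dien-1-yl]-3-(2-methylbut-3-en-2-yl)indole-1-carboxylate F1. An enantioselective Diels–Alder reaction of F1 with methacrolein under a triflimide-activated chiral oxazaborolidine Lewis acid (CH2Cl2, −78 to −40 °C) should give the aldehyde tert-butyl 5-[(1S,6S)-6-formyl-3,6-dimethylcyclohex-2-en-1-yl]-3-(2-methylbut-3-en-2-yl)indole-1-carboxylate F2. The terminal aryl group and the internal methyl group of the diene both direct the formyl-bearing carbon next to the aryl-bearing carbon, and the formyl-endo transition state places CHO cis to the aryl group. Takai olefination of F2 (CrCl2, CHI3, THF) would give the vinyl iodide tert-butyl 5-[(1R,6S)-6-[(E)-2-iodoethenyl]-3,6-dimethylcyclohex-2-en-1-yl]-3-(2-methylbut-3-en-2-yl)indole-1-carboxylate F3. Suzuki–Miyaura coupling of F3 with boronic acid 11 (Pd(PPh3)4, aq. K3PO4, THF, 50 °C) then gives 17.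

2. Step 4.
   - What may go wrong: acid-promoted 1,2-shift or loss of the tertiary allyl group from C3 of the protonated indole, and sluggish sigmatropic rearrangement of the deactivated bromophenylhydrazone with decomposition of the aldehyde-derived hydrazone.
   - Fallback, setting out from 5 and returning at 8: condensation of 5 with 4-bromo-2-iodoaniline forms the enamine 4-bromo-N-[(1E)-3,3-dimethylpenta-1,4-dien-1-yl]-2-iodoaniline F4 in the flask. Pd(OAc)2/DABCO in DMF at 85 °C closes the pyrrole ring by intramolecular Heck-type arylation of the enamine at the C–I bond. The C–Br bond is not activated without a phosphine, and the conditions are basic throughout, so 8 is reached without acid.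

3. Step 3.
   - What may go wrong: over-reduction of the aluminium hemiacetal to the primary alcohol, and evaporative loss of the volatile aldehyde during isolation.
   - Fallback, setting out from 4 and returning at 5: full reduction with LiAlH4 (Et2O, 0 °C) gives 3,3-dimethylpent-4-en-1-ol F5. Swern oxidation (oxalyl chloride, DMSO, Et3N, CH2Cl2, −78 °C) gives 5, which is carried as a dried solution into step 4 without concentration.

**Further compounds**

F1 | step 11 | tert-butyl 5-[(1E)-3-methylbuta-1,3-dien-1-yl]-3-(2-methylbut-3-en-2-yl)indole-1-carboxylate | C=C(C)/C=C/c1ccc2n(C(=O)OC(C)(C)C)cc(C(C)(C)C=C)c2c1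
F2 | step 11 | tert-butyl 5-[(1S,6S)-6-formyl-3,6-dimethylcyclohex-2-en-1-yl]-3-(2-methylbut-3-en-2-yl)indole-1-carboxylate | O=C[C@@]1(C)CCC(C)=C[C@H]1c1ccc2n(C(=O)OC(C)(C)C)cc(C(C)(C)C=C)c2c1
F3 | step 11 | tert-butyl 5-[(1R,6S)-6-[(E)-2-iodoethenyl]-3,6-dimethylcyclohex-2-en-1-yl]-3-(2-methylbut-3-en-2-yl)indole-1-carboxylate | I/C=C/[C@@]1(C)CCC(C)=C[C@H]1c1ccc2n(C(=O)OC(C)(C)C)cc(C(C)(C)C=C)c2c1
F4 | step 4 | 4-bromo-N-[(1E)-3,3-dimethylpenta-1,4-dien-1-yl]-2-iodoaniline | C=CC(C)(C)/C=C/Nc1ccc(Br)cc1I
F5 | step 3 | 3,3-dimethylpent-4-en-1-ol | C=CC(C)(C)CCO
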